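(The numbers of this flask belong to no real substance; what happens was integrated by code.)

The free catalyst makes target from starting material, while target and starting material also combine to side product, so the flask to watch is a race between these two routes.

    starting material + free catalyst → catalyst intermediate (k1 = 42900 /M/s)
    catalyst intermediate → free catalyst + target (k2 = 34.5 /s)
    starting material + target → side product (k3 = 82.8 /M/s)

starting material 0.0010 M; free catalyst 10 µM; time 2.0 min

1. which holds at 2.0 min: what has brought the reaction to rest, or that it has not come to rest (no working catalyst is left / it is still moving / forward and back rates have come level / all of the starting material has reacted)
2. how much of the starting material has reacted by 2.0 min
3. how much target there is at 2.0 min, in percent of the starting material charged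

- a species is counted by the starting material in it: one side product counts as two
- the reaction counts as stopped when no species that holds the starting material changes by six tenths of a point or more over the second half of the time
- run time (flask): 2.0 min

The concentration that sets the order of the catalytic rate is c(start) against the Michaelis constant Km = 0.804 mM. At the charge of 0.0010 M the order lies between zero and one. That rate, 34.5 /s · c(catalyst) · c(start)/(Km + c(start)), with c(catalyst) the catalyst charged, still brings c(start) to 1% of its charge in about 13.6 s, far shorter than 2.0 min. So I commit to full conversion, and the yield is the open question.

With the catalyst intermediate in steady state, side rate over catalytic rate is a = 82.8 /M/s · c(target) · (Km + c(start))/(34.5 /s · c(catalyst)), and each starting material reacted gains (1 − a)/(1 + a) target. Target stands no higher than what has reacted. Averaging a over conversion on that limit gives my loss number, L = 0.137. The bound from below is a yield of 1 − 2L = 72.7%. For the bound from above, a stays under 0.433, so target is at least 39.6% of what reacted, and the yield is at most 94.6%.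

The forecast says all of the starting material has reacted, with 100% conversion and 79.6% target, adding “the target is then stable because its only consumer is gone”. That yield lies above my floor and below my ceiling.

In the flask all of the starting material has reacted, with 100% conversion and 79.8% target, and side product already stands at 15.9% after 0.100 min. In this flask target falls short of the charge by 20.2%, less than the 27.4% that 2L allows. In the neighbour flask charged with 1.7 × 10⁻⁵ M of free catalyst, L is 0.0803, smaller than in the first flask, which raises the floor to 83.9%. That neighbour flask gives target at 86.8%.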